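The vessel differs across your four set-ups, but the charge does not, so that is where I start. You asked for a quick number, and your hunch is the slow feed.

| flask | starting complex | incoming ligand | leaving ligand | remark | time |
|---|---|---|---|---|---|
| gamma | 0.099 M | 0.119 M | 0.099 M | run made earlier |  |
| epsilon | 0.099 M | 0.17 M | 0.099 M | run made earlier |  |
| beta | 0.099 M | 0.26 M | 0.099 M | run made earlier |  |
| south-west | 0.099 M (fed, over 12.0 h) | 0.119 M | 0.0990 M | all but starting complex at the start; starting complex goes in evenly over 12.0 h, the run ends at 12 h | 12 h |
| south | 0.099 M | 0.119 M | 0.0990 M | a single well-mixed tank run continuously and read at steady state, 36.0 h in it on average |  |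
| north-west | 0.099 M | 0.119 M | 0.0990 M | a closed flask charged with all of it at once and left for 12 h | 12 h |
| west | 0.099 M | 0.119 M | 0.0990 M | a single well-mixed tank run continuously and read at steady state, 12 h in it on average |  |

| run | time / h | complex with three exchanged / % |
|---|---|---|
| gamma | 1.33 | 0.2 |
| gamma | 2.50 | 1.0 |
| gamma | 4.00 | 0 |
| gamma | 5.00 | 3.1 |
| gamma | 6.00 | 3.2 |
| gamma | 8.00 | 6.3 |
| epsilon | 0.667 | 0.1 |
| epsilon | 2.00 | 1.0 |
| epsilon | 3.00 | 1.6 |
| epsilon | 5.00 | 4.0 |
| epsilon | 8.00 | 8.8 |
| epsilon | 10.0 | 13.7 |
| beta | 1.50 | 0.8 |
| beta | 3.00 | 5.0 |
| beta | 5.00 | 12.5 |
| beta | 6.00 | 15.4 |
| beta | 8.00 | 20.3 |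
| beta | 10.0 | 29.7 |

(scatter of a reading: 1 percentage point)

- the stated concentrations are those of everything mixed, before any reaction; amounts are the same in each set-up
- the feed brings no volume worth counting
- the earlier runs were made in a closed, stirred flask
- a reading or a percentage of complex with three exchanged counts all its forms, free or not

- the set-up with the highest amount of complex with three exchanged at the outlet or at the end, in percent of the starting complex put in ("none" if the first two lie within 2 percentage points) (south-west / south / north-west / west / none)
- amount of complex with three exchanged at the outlet or at the end, in percent of the starting complex put in, south-west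
- amount of complex with three exchanged at the outlet or at the end, in percent of the starting complex put in, south
- amount of complex with three exchanged at the outlet or at the end, in percent of the starting complex put in, north-west
- amount of complex with three exchanged at the outlet or at the end, in percent of the starting complex put in, west

1. Each complex with three exchanged costs 3 incoming ligand. The total ligand spent, divided by the total of that complex made, counted from the charge to the end or the outlet, is therefore at least 3; this bound on the totals needs no rate constant.

2. Incoming ligand is charged at 1.20 per starting complex, so it is the limiting reagent. The charged ligand divided by 3, as a fraction of the charge of starting complex, gives the ligand ceiling: 40.1 %. The four set-ups share it, because their amounts are the same.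

3. The gamma run has this same charge and reads 6.3 % at 8.00 h, which is 15.7 % of the ceiling. It is still rising from 3.2 % at 6.00 h.

4. So I order the set-ups by time in the vessel. South has 36.0 h on average, more than the 12 h of west and north-west. Complex fed evenly in south-west spends 6.00 h in the flask on average, less than the 12 h of north-west. My reckoning therefore differs from your hunch: I put south first, below 40.1 %, and south-west last.

5. The forecast names south at 15 % (range 10 % to 21 %), with north-west at 10 %, west at 8.5 % and south-west at 6 %: “The much longer residence time wins.”

6. South gives 16.5 % and is the best set-up, ahead of west at 8.39 %, north-west at 8.20 % and south-west at 4.19 %.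

    starting complex + incoming ligand → leaving ligand + complex with one exchanged (k = 0.570 M⁻¹ h⁻¹)
    complex with one exchanged + incoming ligand → leaving ligand + complex with two exchanged (k = 2.29 M⁻¹ h⁻¹)
    complex with two exchanged + incoming ligand → leaving ligand + complex with three exchanged (k = 1.12 M⁻¹ h⁻¹)
    starting complex → decomposition product (k = 1.04 × 10⁻⁴ h⁻¹)
    complex with three exchanged + incoming ligand ⇌ idle adduct, settled at all times (K = 4.07 M⁻¹)

At the south outlet, 59.9 % of the charged complex is still starting complex. South's amount is 41.1 % of the ligand ceiling of 40.1 %. South-west, taken to 120 h with all else as it is, gives 21.2 %, which is 52.9 % of that same ceiling.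

The data come from a simulation for an exercise, and the scatter is random.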